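## Retrosynthetic overview

1. Target 23 ⇐ desilylation of 22 ⇐ exo-face hydroboration of the C7 exocyclic methylene of bicycle 16 and double B-alkyl Suzuki coupling with one alkenyl iodide (20). Both geranyl groups (on C5 and on C7) are cut at CH2–CH= into a CH2–boron unit and the same C9 iodide.
2. Key disconnection C6–C7 of ring B (C1–C8–C7–C6–C5–C9): intramolecular B-alkyl Suzuki closure of monocycle 15. Enabling feature: C5 is fully substituted and flanked by the C4 and C9 carbonyls, so it can be built as a prochiral carbon with two identical CH2Bpin arms (no β-hydrogen). The arm on the same face of ring A (C1–C2–C3–C4–C5–C9) as the C8 2-bromoallyl arm becomes C6, the other becomes the CH2 of the bridgehead geranyl, and C7 stays sp2 so its configuration is set afterwards.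
3. Ring A ⇐ [3+3] acylation/Claisen annulation of the dianion of aryl diketone 10 with the acid chloride of malonic half-ester 7, then geminal bis(borylmethylation) at C5.
4. 7 ⇐ enzymatic desymmetrisation of malonate 6 (C1, the only stereocentre carried in). The C1–C8 vicinal quaternary bond comes from propargylation of dimethyl malonate with a tertiary propargylic chloride, then prenylation and alkyne bromoboration.
5. Order of ring formation: ring A (step 7), then ring B (step 9, which also fixes C5); C7 is configured in step 12.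

Key step: step 9

Assumption: pig liver esterase is taken to deliver the (R)-half-ester 7; the sense and level of selection for so hindered a malonate cannot be predicted, and the resolution fallback reaches the same enantiomer.
Remark: the β-triketone intermediates and the target are written as single enol tautomers.

## Route

Step 1
Reactants: 1 dimethyl malonate; 2 3-chloro-3-methylbut-1-yne
Product: 3 dimethyl 2-(2-methylbut-3-yn-2-yl)propanedioate
Conditions: NaOMe, MeOH, 0 → 23 °C
Reagents that add atoms: none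
Why: Propargylic substitution of the tertiary acetylenic chloride (through its zwitterion/vinylidene carbene) by the soft malonate anion places the nucleophile on the tertiary carbon, so the C1–C8 bond is made with C8 already quaternary; no stereocentre is formed.

Step 2
Reactants: 3 dimethyl 2-(2-methylbut-3-yn-2-yl)propanedioate; 4 1-bromo-3-methylbut-2-ene
Product: 5 dimethyl 2-(2-methylbut-3-yn-2-yl)-2-(3-methylbut-2-en-1-yl)propanedioate
Conditions: NaH, DMF, 0 → 40 °C
Reagents that add atoms: none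
Why: Malonate alkylation (SN2) with a reactive allylic bromide completes the vicinal quaternary pair C1/C8 from the slim, alkynyl-substituted enolate; the product is prochiral.

Step 3
Reactants: 5 dimethyl 2-(2-methylbut-3-yn-2-yl)-2-(3-methylbut-2-en-1-yl)propanedioate
Product: 6 dimethyl 2-(3-bromo-2-methylbut-3-en-2-yl)-2-(3-methylbut-2-en-1-yl)propanedioate
Conditions: B-Br-9-BBN, CH2Cl2, 0 °C; then AcOH, 0 → 23 °C
Reagents that add atoms: B-bromo-9-borabicyclo[3.3.1]nonane, BrB1C2CCCC1CCC2
Why: Bromoboration of the terminal alkyne (cis addition, bromine on the internal carbon) and protodeboronation give the 2-bromoalk-1-ene, while the trisubstituted prenyl alkene and the esters do not react with the B–Br reagent at 0 °C.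

Step 4
Reactants: 6 dimethyl 2-(3-bromo-2-methylbut-3-en-2-yl)-2-(3-methylbut-2-en-1-yl)propanedioate
Product: 7 (2R)-2-(3-bromo-2-methylbut-3-en-2-yl)-2-(methoxycarbonyl)-5-methylhex-4-enoic acid
Conditions: pig liver esterase, phosphate buffer pH 7.5/DMSO 9:1, 30 °C; acidify to pH 3 on work-up
Reagents that add atoms: water, O
Why: Enzymatic desymmetrisation of a prochiral α,α-disubstituted dimethyl malonate by a carboxylesterase (serine hydrolase) hydrolyses one enantiotopic ester and so sets the quaternary stereocentre C1, the only stereocentre carried into ring A.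

Step 5
Reactants: 8 1-(3,4-dihydroxyphenyl)ethan-1-one
Product: 9 1-[3,4-bis(triisopropylsilyloxy)phenyl]ethan-1-one
Conditions: TIPSCl, imidazole, DMF, 23 → 40 °C
Reagents that add atoms: chlorotriisopropylsilane, CC(C)[Si](Cl)(C(C)C)C(C)C
Why: Silylation masks the catechol with groups that tolerate amide bases, boranes and aqueous carbonate and can be removed by fluoride without acid, which would cyclise the prenylated enol.

Step 6
Reactants: 9 1-[3,4-bis(triisopropylsilyloxy)phenyl]ethan-1-one
Product: 10 1-[3,4-bis(triisopropylsilyloxy)phenyl]butane-1,3-dione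
Conditions: LiN(iPr)2 (2.1 equiv), THF, −78 °C; N-acetylimidazole, −78 → 0 °C; cold dilute HCl work-up
Reagents that add atoms: N-acetylimidazole, CC(=O)n1ccnc1
Why: Claisen-type C-acylation of the ketone lithium enolate with an acyl imidazole gives the β-diketone, the second equivalent of base taking up its acidic proton.

Step 7
Reactants: 7 (2R)-2-(3-bromo-2-methylbut-3-en-2-yl)-2-(methoxycarbonyl)-5-methylhex-4-enoic acid; 10 1-[3,4-bis(triisopropylsilyloxy)phenyl]butane-1,3-dione
Product: 13 (6R)-2-[3,4-bis(triisopropylsilyloxy)benzoyl]-6-(3-bromo-2-methylbut-3-en-2-yl)-3,5-dihydroxy-6-(3-methylbut-2-en-1-yl)cyclohexa-2,4-dien-1-one, via acid chloride 11 (not isolated), via triketo ester 12 (not isolated)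
Conditions: (a) 7, 1-chloro-N,N,2-trimethylprop-1-en-1-amine, CH2Cl2, 0 → 23 °C; (b) dianion of 10 (2 equiv; LiN(iPr)2, THF, −78 °C), add 11, −78 → −40 °C; (c) LiN(SiMe3)2, −40 → 0 °C; pH 5 buffer work-up, product used without storage
Reagents that add atoms: none
Why: γ-Acylation of the β-diketone dianion at its terminal carbon by the acid chloride, then intramolecular Claisen (Dieckmann-type, polyketide-like) condensation of the central carbon onto the remaining ester, closes ring A; C1 is quaternary and cannot epimerise, and the acid chloride/ester difference fixes which carbonyl becomes C9 and which C2.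

Step 8
Reactants: 13 (6R)-2-[3,4-bis(triisopropylsilyloxy)benzoyl]-6-(3-bromo-2-methylbut-3-en-2-yl)-3,5-dihydroxy-6-(3-methylbut-2-en-1-yl)cyclohexa-2,4-dien-1-one; 14 2-(iodomethyl)-4,4,5,5-tetramethyl-1,3,2-dioxaborolane (2.4 equiv)
Product: 15 (6R)-2-[3,4-bis(triisopropylsilyloxy)benzoyl]-6-(3-bromo-2-methylbut-3-en-2-yl)-3-hydroxy-6-(3-methylbut-2-en-1-yl)-4,4-bis[(4,4,5,5-tetramethyl-1,3,2-dioxaborolan-2-yl)methyl]cyclohex-2-ene-1,5-dione
Conditions: NaH (3.1 equiv), THF, −10 → 20 °C
Reagents that add atoms: none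
Why: Double C-alkylation of the only unsubstituted ring carbon (C5) of the vinylogous acid by the SN2-reactive α-iodomethyl boronate, as in the geminal dialkylation of acylphloroglucinols, makes C5 quaternary; the two arms are identical, so no new stereocentre and no cis/trans problem arises.

Step 9
Reactants: 15 (6R)-2-[3,4-bis(triisopropylsilyloxy)benzoyl]-6-(3-bromo-2-methylbut-3-en-2-yl)-3-hydroxy-6-(3-methylbut-2-en-1-yl)-4,4-bis[(4,4,5,5-tetramethyl-1,3,2-dioxaborolan-2-yl)methyl]cyclohex-2-ene-1,5-dione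
Product: 16 (1R,5R)-3-[3,4-bis(triisopropylsilyloxy)benzoyl]-4-hydroxy-8,8-dimethyl-7-methylidene-1-(3-methylbut-2-en-1-yl)-5-[(4,4,5,5-tetramethyl-1,3,2-dioxaborolan-2-yl)methyl]bicyclo[3.3.1]non-3-ene-2,9-dione
Conditions: Pd(dppf)Cl2·CH2Cl2 (10 mol %), Cs2CO3, THF/H2O 10:1, 4 mM, 45 °C
Reagents that add atoms: none
Why: Zerovalent palladium inserts into the C7–Br bond of the 2-bromoallyl arm, base-assisted transmetalation transfers the CH2 of the CH2Bpin arm of prochiral C5 that lies on the same face of ring A as the C8 arm (1,3-diaxial), and reductive elimination from the seven-membered palladacycle forms C6–C7. The closest known reaction type is the intramolecular B-alkyl Suzuki–Miyaura cyclisation, together with the cross-coupling of boron homoenolates (β-boryl ketones) with alkenyl halides. Ring B (C1–C8–C7–C6–C5–C9) is closed in a 6-exo sense with respect to the C7=CH2 unit, which stays exocyclic, so C7 remains sp2 and unconfigured here. The only new stereocentre is C5: of its two identical arms only the one cis to the C8 chain can reach C7, so the C1 configuration alone dictates that of C5 and leaves the other CH2Bpin in the exo position of the future bridgehead geranyl. The step needs ring closure to beat β-hydride elimination, intermolecular coupling and 5-exo Heck insertion of the alkenylpalladium into the C1 prenyl group: C5 is fully substituted so the C6–Pd alkyl has no β-hydrogen, high dilution suppresses dimerisation, and the bidentate phosphine with bromide or hydroxide on palladium at 45 °C leaves no free site for the trisubstituted alkene.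

Step 10
Reactants: 17 5-bromo-2-methylpent-2-ene; 18 lithium acetylide–ethylenediamine complex
Product: 19 6-methylhept-5-en-1-yne
Conditions: DMSO, 10 → 23 °C
Reagents that add atoms: none
Why: SN2 alkylation of the acetylide by the primary homoallylic bromide.

Step 11
Reactants: 19 6-methylhept-5-en-1-yne
Product: 20 (1E)-1-iodo-2,6-dimethylhepta-1,5-diene
Conditions: AlMe3, Cp2ZrCl2 (25 mol %), CH2Cl2, 0 → 23 °C; then I2, THF, −30 → 0 °C
Reagents that add atoms: trimethylaluminium, C[Al](C)C; iodine, II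
Why: Zirconium-catalysed carboalumination (Negishi) adds methyl and aluminium syn across the alkyne with aluminium at the terminus, and iodinolysis with retention gives the E-iodide.

Step 12
Reactants: 16 (1R,5R)-3-[3,4-bis(triisopropylsilyloxy)benzoyl]-4-hydroxy-8,8-dimethyl-7-methylidene-1-(3-methylbut-2-en-1-yl)-5-[(4,4,5,5-tetramethyl-1,3,2-dioxaborolan-2-yl)methyl]bicyclo[3.3.1]non-3-ene-2,9-dione; 20 (1E)-1-iodo-2,6-dimethylhepta-1,5-diene (2.6 equiv)
Product: 22 (1R,5R,7R)-3-[3,4-bis(triisopropylsilyloxy)benzoyl]-5,7-bis[(2E)-3,7-dimethylocta-2,6-dien-1-yl]-4-hydroxy-8,8-dimethyl-1-(3-methylbut-2-en-1-yl)bicyclo[3.3.1]non-3-ene-2,9-dione, via alkylborane 21 (not isolated)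
Conditions: 9-BBN-H (3 equiv), THF, 0 → 23 °C; then 20, Pd(dppf)Cl2·CH2Cl2 (10 mol %), AsPh3, Cs2CO3, DMF/H2O, 23 °C then 65 °C
Reagents that add atoms: none
Why: 9-BBN hydroborates the 1,1-disubstituted C7 methylene in preference to the trisubstituted prenyl alkene and delivers hydrogen to C7 from the exo face of ring B (the endo face is screened by ring A around C3), which sets C7 with its CH2B group endo (7R); both the B-alkyl-9-BBN at C7 and the less reactive CH2Bpin at C5 then undergo B-alkyl Suzuki–Miyaura coupling with retention of the E geometry of 20, the acidic enol having taken up one equivalent of borane as a boron enolate that is hydrolysed in the aqueous coupling medium.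

Step 13
Reactants: 22 (1R,5R,7R)-3-[3,4-bis(triisopropylsilyloxy)benzoyl]-5,7-bis[(2E)-3,7-dimethylocta-2,6-dien-1-yl]-4-hydroxy-8,8-dimethyl-1-(3-methylbut-2-en-1-yl)bicyclo[3.3.1]non-3-ene-2,9-dione
Product: 23 (1R,5R,7R)-3-(3,4-dihydroxybenzoyl)-5,7-bis[(2E)-3,7-dimethylocta-2,6-dien-1-yl]-4-hydroxy-8,8-dimethyl-1-(3-methylbut-2-en-1-yl)bicyclo[3.3.1]non-3-ene-2,9-dione
Conditions: Bu4NF, AcOH, THF, 0 °C, under argon
Reagents that add atoms: none
Why: Buffered fluoride desilylation frees the catechol without acid (which would cyclise the prenyl and geranyl groups onto the enol) and without strong base or air oxidation.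

## Compound list

1 | dimethyl malonate (dimethyl propanedioate) | COC(=O)CC(=O)OC | starting material
2 | 3-chloro-3-methylbut-1-yne | CC(C)(Cl)C#C | starting material
3 | dimethyl 2-(2-methylbut-3-yn-2-yl)propanedioate | COC(=O)C(C(=O)OC)C(C)(C)C#C | intermediate
4 | 1-bromo-3-methylbut-2-ene (prenyl bromide) | CC(C)=CCBr | starting material
5 | dimethyl 2-(2-methylbut-3-yn-2-yl)-2-(3-methylbut-2-en-1-yl)propanedioate | COC(=O)C(CC=C(C)C)(C(=O)OC)C(C)(C)C#C | intermediate
6 | dimethyl 2-(3-bromo-2-methylbut-3-en-2-yl)-2-(3-methylbut-2-en-1-yl)propanedioate | COC(=O)C(CC=C(C)C)(C(=O)OC)C(C)(C)C(Br)=C | intermediate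
7 | (2R)-2-(3-bromo-2-methylbut-3-en-2-yl)-2-(methoxycarbonyl)-5-methylhex-4-enoic acid | OC(=O)[C@](CC=C(C)C)(C(=O)OC)C(C)(C)C(Br)=C | intermediate
8 | 1-(3,4-dihydroxyphenyl)ethan-1-one | CC(=O)c1ccc(O)c(O)c1 | starting material
9 | 1-[3,4-bis(triisopropylsilyloxy)phenyl]ethan-1-one | CC(=O)c1ccc(O[Si](C(C)C)(C(C)C)C(C)C)c(O[Si](C(C)C)(C(C)C)C(C)C)c1 | intermediate
10 | 1-[3,4-bis(triisopropylsilyloxy)phenyl]butane-1,3-dione | CC(=O)CC(=O)c1ccc(O[Si](C(C)C)(C(C)C)C(C)C)c(O[Si](C(C)C)(C(C)C)C(C)C)c1 | intermediate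
11 | methyl (2S)-2-(3-bromo-2-methylbut-3-en-2-yl)-2-(chlorocarbonyl)-5-methylhex-4-enoate (same spatial arrangement at C1 as 7) | ClC(=O)[C@](CC=C(C)C)(C(=O)OC)C(C)(C)C(Br)=C | intermediate
12 | methyl (2R)-7-[3,4-bis(triisopropylsilyloxy)phenyl]-2-(3-bromo-2-methylbut-3-en-2-yl)-2-(3-methylbut-2-en-1-yl)-3,5,7-trioxoheptanoate | O=C(CC(=O)CC(=O)c1ccc(O[Si](C(C)C)(C(C)C)C(C)C)c(O[Si](C(C)C)(C(C)C)C(C)C)c1)[C@](CC=C(C)C)(C(=O)OC)C(C)(C)C(Br)=C | intermediate
13 | (6R)-2-[3,4-bis(triisopropylsilyloxy)benzoyl]-6-(3-bromo-2-methylbut-3-en-2-yl)-3,5-dihydroxy-6-(3-methylbut-2-en-1-yl)cyclohexa-2,4-dien-1-one | C1=C(O)[C@](CC=C(C)C)(C(=O)C(C(=O)c2ccc(O[Si](C(C)C)(C(C)C)C(C)C)c(O[Si](C(C)C)(C(C)C)C(C)C)c2)=C1O)C(C)(C)C(Br)=C | intermediate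
14 | 2-(iodomethyl)-4,4,5,5-tetramethyl-1,3,2-dioxaborolane | ICB1OC(C)(C)C(C)(C)O1 | starting material
15 | (6R)-2-[3,4-bis(triisopropylsilyloxy)benzoyl]-6-(3-bromo-2-methylbut-3-en-2-yl)-3-hydroxy-6-(3-methylbut-2-en-1-yl)-4,4-bis[(4,4,5,5-tetramethyl-1,3,2-dioxaborolan-2-yl)methyl]cyclohex-2-ene-1,5-dione | CC1(C)OB(CC2(CB3OC(C)(C)C(C)(C)O3)C(=O)[C@](CC=C(C)C)(C(=O)C(C(=O)c4ccc(O[Si](C(C)C)(C(C)C)C(C)C)c(O[Si](C(C)C)(C(C)C)C(C)C)c4)=C2O)C(C)(C)C(Br)=C)OC1(C)C | intermediate
16 | (1R,5R)-3-[3,4-bis(triisopropylsilyloxy)benzoyl]-4-hydroxy-8,8-dimethyl-7-methylidene-1-(3-methylbut-2-en-1-yl)-5-[(4,4,5,5-tetramethyl-1,3,2-dioxaborolan-2-yl)methyl]bicyclo[3.3.1]non-3-ene-2,9-dione | C=C1C[C@@]2(CB3OC(C)(C)C(C)(C)O3)C(=O)[C@](CC=C(C)C)(C(=O)C(C(=O)c4ccc(O[Si](C(C)C)(C(C)C)C(C)C)c(O[Si](C(C)C)(C(C)C)C(C)C)c4)=C2O)C1(C)C | intermediate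
17 | 5-bromo-2-methylpent-2-ene | CC(C)=CCCBr | starting material
18 | lithium acetylide–ethylenediamine complex | [Li+].[C-]#C.NCCN | starting material
19 | 6-methylhept-5-en-1-yne | CC(C)=CCCC#C | intermediate
20 | (1E)-1-iodo-2,6-dimethylhepta-1,5-diene | CC(C)=CCC/C(C)=C/I | intermediate
21 | (1R,5R,7R)-7-[(9-borabicyclo[3.3.1]nonan-9-yl)methyl]-3-[3,4-bis(triisopropylsilyloxy)benzoyl]-4-hydroxy-8,8-dimethyl-1-(3-methylbut-2-en-1-yl)-5-[(4,4,5,5-tetramethyl-1,3,2-dioxaborolan-2-yl)methyl]bicyclo[3.3.1]non-3-ene-2,9-dione (CH2B on C7 endo, toward C3; shown as the free enol) | C(B1C2CCCC1CCC2)[C@@H]3C[C@@]4(CB5OC(C)(C)C(C)(C)O5)C(=O)[C@](CC=C(C)C)(C(=O)C(C(=O)c6ccc(O[Si](C(C)C)(C(C)C)C(C)C)c(O[Si](C(C)C)(C(C)C)C(C)C)c6)=C4O)C3(C)C | intermediate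
22 | (1R,5R,7R)-3-[3,4-bis(triisopropylsilyloxy)benzoyl]-5,7-bis[(2E)-3,7-dimethylocta-2,6-dien-1-yl]-4-hydroxy-8,8-dimethyl-1-(3-methylbut-2-en-1-yl)bicyclo[3.3.1]non-3-ene-2,9-dione | CC(C)=CCC/C(C)=C/C[C@@H]1C[C@@]2(C/C=C(\C)CCC=C(C)C)C(=O)[C@](CC=C(C)C)(C(=O)C(C(=O)c3ccc(O[Si](C(C)C)(C(C)C)C(C)C)c(O[Si](C(C)C)(C(C)C)C(C)C)c3)=C2O)C1(C)C | intermediate
23 | (1R,5R,7R)-3-(3,4-dihydroxybenzoyl)-5,7-bis[(2E)-3,7-dimethylocta-2,6-dien-1-yl]-4-hydroxy-8,8-dimethyl-1-(3-methylbut-2-en-1-yl)bicyclo[3.3.1]non-3-ene-2,9-dione (C7 geranyl endo, C7–H exo) | CC(C)=CCC/C(C)=C/C[C@@H]1C[C@@]2(C/C=C(\C)CCC=C(C)C)C(=O)[C@](CC=C(C)C)(C(=O)C(C(=O)c3ccc(O)c(O)c3)=C2O)C1(C)C | target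

## Step count and risks

Total step count: 13. Longest linear sequence: 9 steps (1, 2, 3, 4, 7, 8, 9, 12, 13).

The three steps most likely to fail:

Step 9 (key ring closure). Transmetalation of the neopentyl-type alkyl pinacol boronate may be slow. The alkenylpalladium intermediate could then be diverted into 5-exo Heck insertion into the C1 prenyl group or into protodebromination, or the monocycle could lose its bromoallyl arm from C1 by a thermal [3,3] shift. The fallback replaces the boron arms and palladium by carboxylate arms and a nickel-mediated radical closure. It sets out from 13 and comes back to the route at 22. Double C-alkylation of 13 with sodium iodoacetate (NaH, THF/DMF, 0 → 20 °C) should give the diacid F1. Activation in the flask with N-hydroxyphthalimide and N,N'-diisopropylcarbodiimide should give the bis(N-acyloxyphthalimide) F2. Reductive decarboxylative alkenylation (NiBr2·glyme, 4,4'-di-tert-butyl-2,2'-bipyridine, Zn, DMA, 23 °C, in the presence of 20) should couple the arm cis to the bromoalkene intramolecularly (C6–C7) and the other arm with 20, giving the C5-geranyl 7-methylene bicycle F3. Hydroboration of F3 with 9-BBN and B-alkyl Suzuki coupling with one equivalent of 20, as in step 12, returns the material to 22.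

Step 8 (bis(borylmethylation)). The enolate oxygen may attack boron and then shift to carbon (net O-alkylation), or the reaction may stall after one alkylation. The fallback uses a tetracoordinate borate electrophile that cannot bind the enolate oxygen, and carries trifluoroborates through the ring closure. It sets out from 13 and comes back at 22. Alkylation of 13 with potassium (bromomethyl)trifluoroborate (KN(SiMe3)2, THF/DMSO) should give the dipotassium bis(trifluoroborate) F4. Ring closure under aqueous trifluoroborate cross-coupling conditions (Pd(OAc)2, RuPhos, K2CO3, toluene/H2O) should give the bicyclic potassium trifluoroborate F5. F5 then enters step 12 in place of 16 and gives 22.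

Step 4 (enzymatic desymmetrisation). The hindered diester may not be accepted by the esterase, or the enantiotopic esters may be poorly distinguished. The fallback is a classical resolution; it sets out from 6 and comes back at 7. Mono-saponification of 6 (KOH, 1 equiv, MeOH/H2O) should give the racemic half-ester F6. Fractional crystallisation of its salt with 1-phenylethylamine (whichever enantiomer gives the less soluble salt of the (R)-acid) should give the diastereomerically pure ammonium salt F7. Acidification liberates 7.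

Further compounds
F1 | step 9 | 2,2'-{(5R)-3-[3,4-bis(triisopropylsilyloxy)benzoyl]-5-(3-bromo-2-methylbut-3-en-2-yl)-2-hydroxy-5-(3-methylbut-2-en-1-yl)-4,6-dioxocyclohex-2-ene-1,1-diyl}diacetic acid | OC(=O)CC1(CC(=O)O)C(=O)[C@](CC=C(C)C)(C(=O)C(C(=O)c2ccc(O[Si](C(C)C)(C(C)C)C(C)C)c(O[Si](C(C)C)(C(C)C)C(C)C)c2)=C1O)C(C)(C)C(Br)=C
F2 | step 9 | bis(1,3-dioxoisoindolin-2-yl) diester of F1 | O=C(CC1(CC(=O)ON2C(=O)c3ccccc3C2=O)C(=O)[C@](CC=C(C)C)(C(=O)C(C(=O)c4ccc(O[Si](C(C)C)(C(C)C)C(C)C)c(O[Si](C(C)C)(C(C)C)C(C)C)c4)=C1O)C(C)(C)C(Br)=C)ON5C(=O)c6ccccc6C5=O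
F3 | step 9 | (1R,5R)-3-[3,4-bis(triisopropylsilyloxy)benzoyl]-5-[(2E)-3,7-dimethylocta-2,6-dien-1-yl]-4-hydroxy-8,8-dimethyl-7-methylidene-1-(3-methylbut-2-en-1-yl)bicyclo[3.3.1]non-3-ene-2,9-dione | C=C1C[C@@]2(C/C=C(\C)CCC=C(C)C)C(=O)[C@](CC=C(C)C)(C(=O)C(C(=O)c3ccc(O[Si](C(C)C)(C(C)C)C(C)C)c(O[Si](C(C)C)(C(C)C)C(C)C)c3)=C2O)C1(C)C
F4 | step 8 | dipotassium salt of the analogue of 15 with two CH2BF3 arms on C5 (R at the prenyl-bearing carbon) | [K+].[K+].F[B-](F)(F)CC1(C[B-](F)(F)F)C(=O)[C@](CC=C(C)C)(C(=O)C(C(=O)c2ccc(O[Si](C(C)C)(C(C)C)C(C)C)c(O[Si](C(C)C)(C(C)C)C(C)C)c2)=C1O)C(C)(C)C(Br)=C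
F5 | step 8 | potassium salt of the analogue of 16 with a CH2BF3 group on C5, (1R,5R) | [K+].C=C1C[C@@]2(C[B-](F)(F)F)C(=O)[C@](CC=C(C)C)(C(=O)C(C(=O)c3ccc(O[Si](C(C)C)(C(C)C)C(C)C)c(O[Si](C(C)C)(C(C)C)C(C)C)c3)=C2O)C1(C)C
F6 | step 4 | racemic 2-(3-bromo-2-methylbut-3-en-2-yl)-2-(methoxycarbonyl)-5-methylhex-4-enoic acid | OC(=O)C(CC=C(C)C)(C(=O)OC)C(C)(C)C(Br)=C
F7 | step 4 | 1-phenylethylammonium (2R)-2-(3-bromo-2-methylbut-3-en-2-yl)-2-(methoxycarbonyl)-5-methylhex-4-enoate (amine stereochemistry not shown) | [O-]C(=O)[C@](CC=C(C)C)(C(=O)OC)C(C)(C)C(Br)=C.CC([NH3+])c1ccccc1
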